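**Retrosynthetic overview** (locants follow the prostanoid numbering of the target: C9 ketone, C10 bromide, C12 carbinol, C8 ring CH, C7 acetoxy carbon)
- The C7 acetate comes from the C7 alcohol; the C7–C8 bond is made last by an anti-selective aldol between the dianion of the bromo-hydroxy-cyclopentenone and methyl (Z)-7-oxohept-5-enoate.
- The 10-bromo-enone comes from a ring silyl enol ether: bromination at C10, then loss of the C11 sulfinyl group as sulfenic acid.
- Key step, which forms the only ring: a methyl ketone enolate (C8/C12) adds to a β-sulfinyl acryloylsilane (C9–C11). Brook rearrangement then turns C9–C11 into a homoenolate whose β-carbon C11 closes on the C12 ketone, so two normally electrophilic carbons are joined. The sulfinyl group on C11 is intended to set C12 and is also the later leaving group.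
- Building blocks: a regiodefined enolate precursor from acetylene carbocupration, the acryloylsilane from methoxyallene, the Z-enal by Z-selective cross-metathesis.

Assumption: solutions of pentylmagnesium bromide, n-BuLi, t-BuLi, MeLi and LDA, bis(trimethylsilyl) peroxide and menthyl p-toluenesulfinate are bought.

**Step 1**
Reactants: 1 pentylmagnesium bromide; 2 acetylene; 3 2,3-dibromoprop-1-ene
Product: 6 (4Z)-2-bromoundeca-1,4-diene, via pentylcopper 4 (not isolated), via (Z)-hept-1-enylcopper 5 (not isolated)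
Conditions: 1, CuBr·SMe2 (1.0 equiv), Et2O/Me2S, −45 °C; 2 (1.0 equiv), −50 → −25 °C; 3, THF, −30 → 0 °C
Reagents that add atoms: none
Why: Normant syn-carbocupration of acetylene gives only the (Z)-alkenylcopper, and its allylic substitution on 3 (SN2 and SN2' give the same product) keeps the Z geometry of C14=C15.

**Step 2**
Reactants: 6 (4Z)-2-bromoundeca-1,4-diene
Product: 8 (4Z)-2-(trimethylsilyloxy)undeca-1,4-diene, via (4Z)-undeca-1,4-dien-2-yllithium 7 (not isolated)
Conditions: t-BuLi (2.0 equiv), Et2O, −78 °C; Me3SiOOSiMe3 (1.0 equiv), −78 → 0 °C; non-aqueous work-up, distil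
Reagents that add atoms: bis(trimethylsilyl) peroxide C[Si](C)(C)OO[Si](C)(C)C
Why: Br–Li exchange followed by electrophilic oxygenation of the alkenyllithium with the silyl peroxide gives the methyl-side silyl enol ether regiospecifically, which deprotonation of the β,γ-unsaturated ketone (more acidic allylic CH2) could not.

**Step 3**
Reactants: 9 methoxyallene; 10 menthyl 4-methylbenzenesulfinate, as the single enantiomer that leads to (1S,2R)-17
Product: 15 (2E)-1-[tert-butyl(dimethyl)silyl]-3-(4-methylbenzenesulfinyl)prop-2-en-1-one, via 1-lithio-1-methoxyallene 11 (not isolated), via 1-silyl-1-methoxyallene 12 (not isolated), via 3-lithio-1-silyl-1-methoxyallene 13 (not isolated), via allenyl sulfoxide 14 (not isolated)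
Conditions: 9, n-BuLi, THF, −78 °C; t-BuMe2SiCl, −78 → 0 °C; n-BuLi, −78 °C; add to 10, THF, −78 °C; 1 M H2SO4 (aq), 0 → 20 °C
Reagents that add atoms: tert-butyl(chloro)dimethylsilane CC(C)(C)[Si](C)(C)Cl; water O
Why: α-lithiation/silylation and then γ-lithiation of the silyl allenyl ether, Andersen substitution on the sulfinate with inversion at sulfur (giving a single sulfoxide configuration), and enol ether hydrolysis to the E acylsilane are each known reaction types, here run in one pot.

**Step 4**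
Reactants: 8 (4Z)-2-(trimethylsilyloxy)undeca-1,4-diene; 15 (2E)-1-[tert-butyl(dimethyl)silyl]-3-(4-methylbenzenesulfinyl)prop-2-en-1-one
Product: 17 (1S,2R)-4-{[tert-butyl(dimethyl)silyl]oxy}-2-(4-methylbenzenesulfinyl)-1-[(2Z)-oct-2-en-1-yl]cyclopent-3-en-1-ol, via lithium (4Z)-undeca-1,4-dien-2-olate 16 (not isolated)
Conditions: 8 (1.05 equiv), MeLi (1.0 equiv), THF, 0 → 20 °C; −80 °C, 15; −80 → −30 °C; AcOH, −78 °C; fast chromatography below 0 °C
Reagents that add atoms: none
Why: Proposed new method: a sulfinyl-directed variant of the Brook rearrangement-mediated [3+2] annulation of β-heteroatom-substituted acryloylsilanes with methyl ketone lithium enolates (closest known cases: β-phenylthio and β-trimethylsilyl, racemic), in which 16 adds 1,2 to the acylsilane (C8–C9), C-to-O silyl migration makes C9–C11 a siloxyallyl anion (homoenolate), and its sulfinyl-stabilised C11 closes on the tethered C12 ketone; a lithium bridge between sulfinyl O and ketone O puts S and O cis, and with the p-tolyl group turned away from the ring the appropriate sulfoxide enantiomer is predicted to give (1S,2R)-17, any C12 epimer being a separable diastereomer.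

**Step 5**
Reactants: 17 (1S,2R)-4-{[tert-butyl(dimethyl)silyl]oxy}-2-(4-methylbenzenesulfinyl)-1-[(2Z)-oct-2-en-1-yl]cyclopent-3-en-1-ol
Product: 19 (4S)-2-bromo-4-hydroxy-4-[(2Z)-oct-2-en-1-yl]cyclopent-2-en-1-one, via 2-bromo ketone 18 (not isolated)
Conditions: NBS (1.0 equiv), THF, −78 °C; Et3N (2 equiv), −78 → 0 °C
Reagents that add atoms: N-bromosuccinimide O=C1CCC(=O)N1Br
Why: the silyl enol ether is far more nucleophilic than the isolated Z-alkene, so bromination places Br only at C10, and E1cB loss of sulfenate from C11 then gives the 2-bromo-enone without touching C12; 17 is an allylic sulfoxide and is used at once to avoid [2,3]-rearrangement.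

**Step 6**
Reactants: 20 methyl hex-5-enoate; 21 (Z)-but-2-ene-1,4-diol
Product: 22 methyl (5Z)-7-hydroxyhept-5-enoate
Conditions: 21 (3 equiv), Ru(=CH-C6H4-2-OiPr)(SIMes)(S2C6H2Cl2-3,6) (5 mol %), THF, 22 °C
Reagents that add atoms: none
Why: Z-selective cross-metathesis with the ruthenium dithiolate catalyst transfers the cis geometry of the diol and sets the 5Z alkene.

**Step 7**
Reactants: 22 methyl (5Z)-7-hydroxyhept-5-enoate
Product: 23 methyl (5Z)-7-oxohept-5-enoate
Conditions: Dess–Martin periodinane (1.2 equiv), 2,6-lutidine, CH2Cl2, 0 °C; used at once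
Reagents that add atoms: none
Why: buffered Dess–Martin oxidation of the allylic alcohol is fast at 0 °C and avoids the acid or nucleophile catalysis that isomerises Z-enals.

**Step 8**
Reactants: 19 (4S)-2-bromo-4-hydroxy-4-[(2Z)-oct-2-en-1-yl]cyclopent-2-en-1-one; 23 methyl (5Z)-7-oxohept-5-enoate
Product: 25 methyl (5Z,7S)-7-[(1R,2S)-4-bromo-2-hydroxy-2-[(2Z)-oct-2-en-1-yl]-5-oxocyclopent-3-en-1-yl]-7-hydroxyhept-5-enoate, via dilithium alkoxide dienolate 24 (not isolated)
Conditions: LDA (2.1 equiv), THF, −78 °C; 23 (1.2 equiv), −78 °C, 10 min; AcOH, −78 °C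
Reagents that add atoms: none
Why: lithium aldol addition in which the ring-locked E enolate reacts through a Zimmerman–Traxler chair to give the anti (7S,8R) adduct, on the face bearing the C12–OLi and away from the octenyl chain, so the new chain is trans to the octenyl group.

**Step 9**
Reactants: 25 methyl (5Z,7S)-7-[(1R,2S)-4-bromo-2-hydroxy-2-[(2Z)-oct-2-en-1-yl]-5-oxocyclopent-3-en-1-yl]-7-hydroxyhept-5-enoate
Product: 26 methyl (5Z,7S)-7-acetoxy-7-[(1R,2S)-4-bromo-2-hydroxy-2-[(2Z)-oct-2-en-1-yl]-5-oxocyclopent-3-en-1-yl]hept-5-enoate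
Conditions: Ac2O (1.5 equiv), pyridine, DMAP (5 mol %), CH2Cl2, 0 °C
Reagents that add atoms: acetic anhydride CC(=O)OC(C)=O
Why: acylation is selective for the secondary C7 alcohol over the hindered tertiary C12 alcohol, and the cold, weakly basic conditions avoid β-elimination of the new acetate.

**Compound list**
1 | pentylmagnesium bromide | CCCCC[Mg]Br | starting material
2 | acetylene | C#C | starting material
3 | 2,3-dibromoprop-1-ene | C=C(Br)CBr | starting material
4 | pentylcopper | CCCCC[Cu] | intermediate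
5 | (Z)-hept-1-en-1-ylcopper | CCCCC/C=C\[Cu] | intermediate
6 | (4Z)-2-bromoundeca-1,4-diene | C=C(Br)C/C=C\CCCCC | intermediate
7 | (4Z)-undeca-1,4-dien-2-yllithium | [Li]C(=C)C/C=C\CCCCC | intermediate
8 | (4Z)-2-(trimethylsilyloxy)undeca-1,4-diene | C=C(O[Si](C)(C)C)C/C=C\CCCCC | intermediate
9 | methoxyallene (1-methoxypropa-1,2-diene) | COC=C=C | starting material
10 | menthyl 4-methylbenzenesulfinate (one enantiomer of the crystalline diastereomer; it and the sulfinyl group it supplies are drawn without their configuration throughout) | CC(C)C1CCC(C)CC1OS(=O)c1ccc(C)cc1 | starting material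
11 | (1-methoxypropa-1,2-dien-1-yl)lithium | [Li]C(OC)=C=C | intermediate
12 | tert-butyl(1-methoxypropa-1,2-dien-1-yl)dimethylsilane | COC(=C=C)[Si](C)(C)C(C)(C)C | intermediate
13 | {3-[tert-butyl(dimethyl)silyl]-3-methoxypropa-1,2-dien-1-yl}lithium | [Li]C=C=C(OC)[Si](C)(C)C(C)(C)C | intermediate
14 | tert-butyl[1-methoxy-3-(4-methylbenzenesulfinyl)propa-1,2-dien-1-yl]dimethylsilane (both allene-axis epimers) | COC(=C=CS(=O)c1ccc(C)cc1)[Si](C)(C)C(C)(C)C | intermediate
15 | (2E)-1-[tert-butyl(dimethyl)silyl]-3-(4-methylbenzenesulfinyl)prop-2-en-1-one | CC(C)(C)[Si](C)(C)C(=O)/C=C/S(=O)c1ccc(C)cc1 | intermediate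
16 | lithium (4Z)-undeca-1,4-dien-2-olate | [Li+].[O-]C(=C)C/C=C\CCCCC | intermediate
17 | (1S,2R)-4-{[tert-butyl(dimethyl)silyl]oxy}-2-(4-methylbenzenesulfinyl)-1-[(2Z)-oct-2-en-1-yl]cyclopent-3-en-1-ol | CCCCC/C=C\C[C@@]1(O)[C@H](S(=O)c2ccc(C)cc2)C=C(O[Si](C)(C)C(C)(C)C)C1 | intermediate
18 | (3S,4S)-2-bromo-4-hydroxy-3-(4-methylbenzenesulfinyl)-4-[(2Z)-oct-2-en-1-yl]cyclopentan-1-one (C2 epimers) | CCCCC/C=C\C[C@@]1(O)[C@H](S(=O)c2ccc(C)cc2)C(Br)C(=O)C1 | intermediate
19 | (4S)-2-bromo-4-hydroxy-4-[(2Z)-oct-2-en-1-yl]cyclopent-2-en-1-one | CCCCC/C=C\C[C@@]1(O)C=C(Br)C(=O)C1 | intermediate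
20 | methyl hex-5-enoate | COC(=O)CCCC=C | starting material
21 | (Z)-but-2-ene-1,4-diol | OC/C=C\CO | starting material
22 | methyl (5Z)-7-hydroxyhept-5-enoate | COC(=O)CCC/C=C\CO | intermediate
23 | methyl (5Z)-7-oxohept-5-enoate | COC(=O)CCC/C=C\C=O | intermediate
24 | dilithium (4S)-2-bromo-4-oxido-4-[(2Z)-oct-2-en-1-yl]cyclopenta-1,5-dien-1-olate | [Li+].[Li+].CCCCC/C=C\C[C@@]1([O-])C=C(Br)C([O-])=C1 | intermediate
25 | methyl (5Z,7S)-7-[(1R,2S)-4-bromo-2-hydroxy-2-[(2Z)-oct-2-en-1-yl]-5-oxocyclopent-3-en-1-yl]-7-hydroxyhept-5-enoate | CCCCC/C=C\C[C@@]1(O)C=C(Br)C(=O)[C@@H]1[C@H](/C=C\CCCC(=O)OC)O | intermediate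
26 | 7-acetoxy-7,8-dihydrobromovulone I, methyl (5Z,7S)-7-acetoxy-7-[(1R,2S)-4-bromo-2-hydroxy-2-[(2Z)-oct-2-en-1-yl]-5-oxocyclopent-3-en-1-yl]hept-5-enoate | CCCCC/C=C\C[C@@]1(O)C=C(Br)C(=O)[C@@H]1[C@H](/C=C\CCCC(=O)OC)OC(C)=O | target

**Totals**
Total step count: 9. Longest linear sequence: 6 steps (1, 2, 4, 5, 8, 9).

**Steps most likely to fail**

Step 4 (key annulation). The enolate may add in conjugate fashion to the sulfinyl enone, the allyl anion may be quenched by the acidic C13–H, or the sulfoxide may control C12 weakly. The fallback sets out from 13 (and uses 16) and comes back at 19. 13 is quenched with diphenyl disulfide to give tert-butyl[1-methoxy-3-(phenylsulfanyl)propa-1,2-dien-1-yl]dimethylsilane F1. Aqueous acid hydrolysis gives (2E)-1-[tert-butyl(dimethyl)silyl]-3-(phenylsulfanyl)prop-2-en-1-one F2, the sulfide reagent for which this annulation type is established. With 16 it gives racemic 4-{[tert-butyl(dimethyl)silyl]oxy}-1-[(2Z)-oct-2-en-1-yl]-2-(phenylsulfanyl)cyclopent-3-en-1-ol F3. mCPBA (1 equiv, −78 °C) oxidises only sulfur, giving racemic 2-(benzenesulfinyl)-4-{[tert-butyl(dimethyl)silyl]oxy}-1-[(2Z)-oct-2-en-1-yl]cyclopent-3-en-1-ol F4. NBS then Et3N, as in step 5, lead through 3-(benzenesulfinyl)-2-bromo-4-hydroxy-4-[(2Z)-oct-2-en-1-yl]cyclopentan-1-one F5 to racemic 2-bromo-4-hydroxy-4-[(2Z)-oct-2-en-1-yl]cyclopent-2-en-1-one F6. Preparative chromatography on a chiral stationary phase then gives 19. Absolute configuration is thus set by resolution instead of by the auxiliary.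

Step 8 (aldol). The Z-enal may isomerise or polymerise under the basic conditions, and the anti/syn ratio at C7 may be modest. The fallback sets out from 19 and comes back at 26. Dianion 24 is combined with methyl 7-oxohept-5-ynoate F7 (Dess–Martin oxidation of bought methyl 7-hydroxyhept-5-ynoate), an aldehyde with no alkene geometry to lose. This gives methyl (7R)-7-[(1R,2S)-4-bromo-2-hydroxy-2-[(2Z)-oct-2-en-1-yl]-5-oxocyclopent-3-en-1-yl]-7-hydroxyhept-5-ynoate F8; the arrangement at C7 is the same as in 25, and the descriptor changes only because the alkynyl carbon outranks C8. Ac2O/pyridine gives methyl (7R)-7-acetoxy-7-[(1R,2S)-4-bromo-2-hydroxy-2-[(2Z)-oct-2-en-1-yl]-5-oxocyclopent-3-en-1-yl]hept-5-ynoate F9. Semi-hydrogenation (H2, Pd/CaCO3 poisoned with Pb(OAc)2, quinoline, EtOAc) sets the 5Z alkene last and gives 26.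

Step 3 (sulfinyl acryloylsilane). The lithiated silyl allenyl ether may attack the sulfinate through its propargylic terminus, or excess organolithium may erode the sulfur configuration. The fallback sets out from 13 and comes back at 15. 13 is quenched with bis(4-methylphenyl) disulfide to give tert-butyl{1-methoxy-3-[(4-methylphenyl)sulfanyl]propa-1,2-dien-1-yl}dimethylsilane F10. Aqueous acid hydrolysis gives (2E)-1-[tert-butyl(dimethyl)silyl]-3-[(4-methylphenyl)sulfanyl]prop-2-en-1-one F11. Enantioselective sulfoxidation with Ti(OiPr)4/diethyl tartrate/H2O/cumene hydroperoxide (Kagan–Modena, CH2Cl2, −20 °C; the tartrate enantiomer found to give the sulfoxide needed in step 4), followed by recrystallisation, gives 15. Sulfur chirality then comes from asymmetric oxidation instead of substitution at sulfur.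

**Further compounds**
F1 | step 4 | tert-butyl[1-methoxy-3-(phenylsulfanyl)propa-1,2-dien-1-yl]dimethylsilane | COC(=C=CSc1ccccc1)[Si](C)(C)C(C)(C)C
F2 | step 4 | (2E)-1-[tert-butyl(dimethyl)silyl]-3-(phenylsulfanyl)prop-2-en-1-one | CC(C)(C)[Si](C)(C)C(=O)/C=C/Sc1ccccc1
F3 | step 4 | racemic 4-{[tert-butyl(dimethyl)silyl]oxy}-1-[(2Z)-oct-2-en-1-yl]-2-(phenylsulfanyl)cyclopent-3-en-1-ol | CCCCC/C=C\CC1(O)C(Sc2ccccc2)C=C(O[Si](C)(C)C(C)(C)C)C1
F4 | step 4 | racemic 2-(benzenesulfinyl)-4-{[tert-butyl(dimethyl)silyl]oxy}-1-[(2Z)-oct-2-en-1-yl]cyclopent-3-en-1-ol | CCCCC/C=C\CC1(O)C(S(=O)c2ccccc2)C=C(O[Si](C)(C)C(C)(C)C)C1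
F5 | step 4 | 3-(benzenesulfinyl)-2-bromo-4-hydroxy-4-[(2Z)-oct-2-en-1-yl]cyclopentan-1-one | CCCCC/C=C\CC1(O)C(S(=O)c2ccccc2)C(Br)C(=O)C1
F6 | step 4 | racemic 2-bromo-4-hydroxy-4-[(2Z)-oct-2-en-1-yl]cyclopent-2-en-1-one | CCCCC/C=C\CC1(O)C=C(Br)C(=O)C1
F7 | step 8 | methyl 7-oxohept-5-ynoate | COC(=O)CCCC#CC=O
F8 | step 8 | methyl (7R)-7-[(1R,2S)-4-bromo-2-hydroxy-2-[(2Z)-oct-2-en-1-yl]-5-oxocyclopent-3-en-1-yl]-7-hydroxyhept-5-ynoate | CCCCC/C=C\C[C@@]1(O)C=C(Br)C(=O)[C@@H]1[C@H](C#CCCCC(=O)OC)O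
F9 | step 8 | methyl (7R)-7-acetoxy-7-[(1R,2S)-4-bromo-2-hydroxy-2-[(2Z)-oct-2-en-1-yl]-5-oxocyclopent-3-en-1-yl]hept-5-ynoate | CCCCC/C=C\C[C@@]1(O)C=C(Br)C(=O)[C@@H]1[C@H](C#CCCCC(=O)OC)OC(C)=O
F10 | step 3 | tert-butyl{1-methoxy-3-[(4-methylphenyl)sulfanyl]propa-1,2-dien-1-yl}dimethylsilane | COC(=C=CSc1ccc(C)cc1)[Si](C)(C)C(C)(C)C
F11 | step 3 | (2E)-1-[tert-butyl(dimethyl)silyl]-3-[(4-methylphenyl)sulfanyl]prop-2-en-1-one | CC(C)(C)[Si](C)(C)C(=O)/C=C/Sc1ccc(C)cc1
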